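(Readings and results come from a simulation with constants of no real substance.)

At early times the east flask showed isomer of the product A at 0% and 1.1%, against a scatter of 1 percentage point, so I handed over the bench with a rule rather than a peak.

common to all: starting material 0.25 M; protic impurity 0.125 M
- east: catalyst 42 mM; the very flask that is asked about, followed so far
- north-west: catalyst 28 mM; run made earlier
- flask: catalyst 42 mM; time 5.0 h

east run (percent of the starting material charged)

| time / min | target / % | isomer of the product A / % |
|---|---|---|
| 6.00 | 1.8 | 0 |
| 20.0 | 2.5 | 1.1 |
| 30.0 | 7.4 | 0 |
| 50.0 | 8.3 | 1.3 |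
| 60.0 | 8.2 | 1.7 |
| 90.0 | 10.5 | 0.6 |

north-west run (percent of the starting material charged)

| time / h | target / % | isomer of the product A / % |
|---|---|---|
| 0.417 | 2.4 | 0.2 |
| 0.667 | 4.3 | 0 |
| 1.00 | 5.8 | 1.4 |
| 2.00 | 12.5 | 0.1 |
| 3.00 | 12.8 | 1.7 |
| 5.00 | 18.3 | 0 |

(standard deviation of a reading: 1 percentage point)

- ratio of target to isomer of the product A at 8.0 min
- ratio of target to isomer of the product A at 50 min
- ratio of target to isomer of the product A at 5.0 h

- the numbers in the tables scatter with a standard deviation of 1 percentage point
- a reading or a percentage of target counts all its forms, free or not

I assumed the catalyst stayed as charged and used catalyst-time, [catalyst] multiplied by time, as the clock, a pseudo-first-order picture. East read 8.3% of target at 35.0 mM·h and north-west read 5.8% at 28.0 mM·h, so target roughly kept step with it. I took the isomer to lie one catalysed step further on, growing as the square of the clock, so that their ratio falls as one over the clock. The last 3 east readings, pooled, gave a ratio of 7.50 near 60.0 min. Multiplied by the clock there, this gave 315 mM·h, the early product: ratio times catalyst-time.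

So I committed to about 56.2 at 8.0 min in this flask, and to nothing at 5.0 h, where the clock stands further on than north-west's, which read 18.3% of target. My advice was to add no catalyst, since on this rule it lowers the early ratio. The forecast said 8, 10 and 14, noting that “Early points hint at a lower ratio and late points at a higher one”; at 8.0 min mine stood higher.

The flask gave 79.7, 20.5 and 16.4.

    starting material + catalyst ⇌ target + catalyst, rate k1*[starting material]*[catalyst] forward; the back reaction follows from the equilibrium constant (K = 0.640, k = 2.50 M⁻¹ h⁻¹)
    target + catalyst ⇌ isomer of the product A + catalyst, rate k2*[catalyst]*[target] forward; the back reaction follows from the equilibrium constant (K = 0.0810, k = 0.360 M⁻¹ h⁻¹)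
    isomer of the product A + catalyst ⇌ isomer of the product B + catalyst, rate k3*[catalyst]*[isomer of the product A] forward; the back reaction follows from the equilibrium constant (K = 2.20, k = 35.0 M⁻¹ h⁻¹)
    isomer of the product B + catalyst ⇌ starting material + catalyst, rate k4*[catalyst]*[isomer of the product B] forward; the back reaction follows from the equilibrium constant (k = 6.70 M⁻¹ h⁻¹)
    starting material + protic impurity → quenched substrate (k = 1.20 M⁻¹ h⁻¹)
    starting material + target ⇌ idle adduct, settled at all times (K = 11.0 M⁻¹)

In this flask the half-life of isomer of the product A by the forward rate alone of its step to isomer of the product B, 0.47 h at 1.36 h, is short against 5.0 h. The early product put 56.2 beside this flask's 79.7. For the neighbour with 0.11 M of catalyst it gave 21.5 at 8.0 min, and that flask gave 35.8.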